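**Assumption:** jaspaquinol has no stereocentres, so "single enantiomer" is taken to mean the single (2E,6E) geometric isomer.

## Retrosynthetic overview

1. Jaspaquinol ⇐ bis-MOM ether 19 ⇐ sulfone 18. The central C5–C4 bond (CH(SO2Ph)–CH2) comes from alkylating C15 allyl sulfone 11 with C13 allylic bromide 17.
2. Sulfone 11 ⇐ B-alkyl Suzuki coupling of cyclohexenyl triflate 4 (from 2-methylcyclohexanone) with the 9-BBN adduct of dienyl silyl ether 7 (from the commercial E-enynol 5).
3. Bromide 17 ⇐ ortho-lithiation and prenylation of bis-MOM hydroquinone, then E-selective SeO2 allylic oxidation and bromination.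
4. No ring is formed in the route: the cyclohexene comes from 2-methylcyclohexanone and the arene from hydroquinone. The C6 alkene geometry is carried from 5; the C2 alkene geometry is set by the SeO2 oxidation.

## Route

**Step 1**
Reactants: 1, 2-methylcyclohexanone (racemic)
Product: 2, 2,6-dimethylcyclohexanone (cis/trans mixture)
Conditions: LDA, THF, −78 °C; MeI, −78 → 0 °C
Reagents that add atoms: iodomethane, CI
Why: Kinetic enolate alkylation; LDA removes the less hindered C6 proton, so methylation occurs there. The cis/trans mixture is irrelevant because both centres are erased by step 3.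

**Step 2**
Reactants: 2, 2,6-dimethylcyclohexanone
Product: 3, 2,2,6-trimethylcyclohexanone (racemic)
Conditions: LDA, THF, −78 → 0 °C; MeI, DMPU, 0 °C → rt
Reagents that add atoms: iodomethane, CI
Why: Enolate alkylation; both α-positions are equivalent methine carbons, so one controlled deprotonation and methylation gives the gem-dimethyl ketone.

**Step 3**
Reactants: 3, 2,2,6-trimethylcyclohexanone
Product: 4, 2,6,6-trimethylcyclohex-1-en-1-yl trifluoromethanesulfonate
Conditions: LDA, THF, −78 → 0 °C; PhNTf2, 0 °C → rt
Reagents that add atoms: N-phenyl-bis(trifluoromethanesulfonimide), O=S(=O)(N(c1ccccc1)S(=O)(=O)C(F)(F)F)C(F)(F)F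
Why: Enol triflate formation; only one α-hydrogen remains, so the tetrasubstituted ring alkene is fixed in the position the target needs.

**Step 4**
Reactants: 5, (2E)-3-methylpent-2-en-4-yn-1-ol
Product: 6, tert-butyldimethyl{[(2E)-3-methylpent-2-en-4-yn-1-yl]oxy}silane
Conditions: TBSCl, imidazole, DMF, 0 °C → rt
Reagents that add atoms: tert-butyldimethylsilyl chloride, CC(C)(C)[Si](C)(C)Cl
Why: Silyl ether protection; it masks the OH from 9-BBN and makes the C6 unit less volatile.

**Step 5**
Reactants: 6, TBS enynyl ether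
Product: 7, tert-butyldimethyl{[(2E)-3-methylpenta-2,4-dien-1-yl]oxy}silane
Conditions: H2 (1 atm, 1.0 equiv uptake), Lindlar catalyst, quinoline, hexane, rt
Reagents that add atoms: none (H2 only)
Why: Lindlar semi-hydrogenation of the terminal alkyne to a vinyl group; the trisubstituted E-alkene is untouched.

**Step 6**
Reactants: 7, dienyl silyl ether; 4, cyclohexenyl triflate
Product: 8, tert-butyldimethyl{[(2E)-3-methyl-5-(2,6,6-trimethylcyclohex-1-en-1-yl)pent-2-en-1-yl]oxy}silane
Conditions: 7, 9-BBN (1.05 equiv), THF, 0 °C → rt; then 4, PdCl2(dppf) (5 mol%), AsPh3, Cs2CO3, DMF/H2O, 50 °C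
Reagents that add atoms: none (9-BBN delivers H only; boron is lost)
Why: B-alkyl Suzuki–Miyaura coupling; 9-BBN adds anti-Markovnikov to the monosubstituted vinyl group only, and the primary borane couples with the triflate. The E-alkene from 5 is not involved.

**Step 7**
Reactants: 8, silyl ether
Product: 9, (2E)-3-methyl-5-(2,6,6-trimethylcyclohex-1-en-1-yl)pent-2-en-1-ol
Conditions: TBAF, THF, 0 °C → rt
Reagents that add atoms: none
Why: Fluoride desilylation; neutral conditions leave both alkenes alone.

**Step 8**
Reactants: 9, allylic alcohol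
Product: 10, 2-[(3E)-5-bromo-3-methylpent-3-en-1-yl]-1,3,3-trimethylcyclohex-1-ene
Conditions: PBr3 (0.4 equiv), pyridine (cat.), Et2O, −10 °C; used crude
Reagents that add atoms: phosphorus tribromide, BrP(Br)Br
Why: Allylic alcohol to bromide substitution as for geranyl bromide; low temperature suppresses allylic transposition and E/Z leakage.

**Step 9**
Reactants: 10, allylic bromide
Product: 11, {[(2E)-3-methyl-5-(2,6,6-trimethylcyclohex-1-en-1-yl)pent-2-en-1-yl]sulfonyl}benzene
Conditions: PhSO2Na, DMF, rt
Reagents that add atoms: sodium benzenesulfinate, [Na+].[O-]S(=O)c1ccccc1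
Why: SN2 S-alkylation of sulfinate at the primary allylic carbon gives the allyl sulfone with the E-alkene retained.

**Step 10**
Reactants: 12, hydroquinone
Product: 13, 1,4-bis(methoxymethoxy)benzene
Conditions: NaH (2.4 equiv), DMF, 0 °C; MOMCl (2.4 equiv), 0 °C → rt
Reagents that add atoms: chloromethyl methyl ether, COCCl
Why: Williamson-type acetal protection; MOM also serves as the ortho-directing group for the next step.

**Step 11**
Reactants: 13, bis-MOM hydroquinone; 14, prenyl bromide (1-bromo-3-methylbut-2-ene)
Product: 15, 1,4-bis(methoxymethoxy)-2-(3-methylbut-2-en-1-yl)benzene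
Conditions: n-BuLi, TMEDA, THF, 0 °C; CuBr·SMe2, −40 °C; 14, −40 °C → rt
Reagents that add atoms: none beyond the two reactants
Why: Directed ortho-metalation, then copper-mediated SN2 allylation; all four ring positions are equivalent, so mono-lithiation gives one regioisomer.

**Step 12**
Reactants: 15, prenyl arene
Product: 16, (2E)-4-[2,5-bis(methoxymethoxy)phenyl]-2-methylbut-2-en-1-ol
Conditions: SeO2 (0.5 equiv), t-BuOOH (3 equiv), salicylic acid (cat.), CH2Cl2, 0 °C → rt; then NaBH4, MeOH, 0 °C
Reagents that add atoms: selenium dioxide, O=[Se]=O; tert-butyl hydroperoxide, CC(C)(C)OO (oxygen source)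
Why: Sharpless SeO2 allylic oxidation (ene reaction, then [2,3]-sigmatropic shift) oxidises the E-methyl of the gem-dimethyl alkene, which sets the E geometry. The borohydride work-up returns any over-oxidised enal to the alcohol.

**Step 13**
Reactants: 16, allylic alcohol
Product: 17, 2-[(2E)-4-bromo-3-methylbut-2-en-1-yl]-1,4-bis(methoxymethoxy)benzene
Conditions: MsCl, Et3N, THF, −40 °C; LiBr, THF, 0 °C; used crude
Reagents that add atoms: lithium bromide, [Li+].[Br-]
Why: Mesylation and SN2 bromide displacement under non-acidic conditions, so the MOM ethers and the E-alkene survive.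

**Step 14**
Reactants: 11, C15 allyl sulfone; 17, C13 allylic bromide
Product: 18, 2-[(2E,6E)-3,7-dimethyl-5-(phenylsulfonyl)-9-(2,6,6-trimethylcyclohex-1-en-1-yl)nona-2,6-dien-1-yl]-1,4-bis(methoxymethoxy)benzene (racemic at C5)
Conditions: 11, n-BuLi (1.05 equiv), THF/DMPU, −78 °C; then 17, −78 → −20 °C
Reagents that add atoms: none beyond the two reactants
Why: Alkylation of an α-sulfonyl allyl carbanion (Julia/Biellmann-type coupling) at the primary allylic bromide joins the two halves; the new sulfone-bearing centre is racemic and is removed in the next step.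

**Step 15**
Reactants: 18, coupled sulfone
Product: 19, 2-[(2E,6E)-3,7-dimethyl-9-(2,6,6-trimethylcyclohex-1-en-1-yl)nona-2,6-dien-1-yl]-1,4-bis(methoxymethoxy)benzene
Conditions: PdCl2(dppp) (10 mol%), LiBHEt3 (2.5 equiv), THF, 0 °C → rt
Reagents that add atoms: none (hydride only)
Why: Pd-catalysed reductive desulfonylation; hydride attacks the less substituted end of the π-allyl (the former sulfone carbon), so the trisubstituted alkene keeps its position and E geometry.

**Step 16**
Reactants: 19, bis-MOM ether
Product: 20, jaspaquinol, 2-[(2E,6E)-3,7-dimethyl-9-(2,6,6-trimethylcyclohex-1-en-1-yl)nona-2,6-dien-1-yl]benzene-1,4-diol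
Conditions: 3 M aq. HCl, MeOH/THF (degassed), rt → 40 °C, Ar; work-up with aq. Na2S2O4 wash
Reagents that add atoms: none
Why: Acid-catalysed acetal hydrolysis frees both phenols; dilute acid at or near room temperature is too mild to protonate the alkenes, and dithionite keeps the product in the hydroquinone oxidation state.

## Compound list

1 | 2-methylcyclohexanone | CC1CCCCC1=O | starting material
2 | 2,6-dimethylcyclohexanone (cis/trans) | CC1CCCC(C)C1=O | intermediate
3 | 2,2,6-trimethylcyclohexanone (racemic) | CC1CCCC(C)(C)C1=O | intermediate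
4 | 2,6,6-trimethylcyclohex-1-en-1-yl triflate | CC1=C(OS(=O)(=O)C(F)(F)F)C(C)(C)CCC1 | intermediate
5 | (2E)-3-methylpent-2-en-4-yn-1-ol | C#C/C(C)=C/CO | starting material
6 | TBS ether of 5 | C#C/C(C)=C/CO[Si](C)(C)C(C)(C)C | intermediate
7 | tert-butyldimethyl{[(2E)-3-methylpenta-2,4-dien-1-yl]oxy}silane | C=C/C(C)=C/CO[Si](C)(C)C(C)(C)C | intermediate
8 | TBS ether of (E)-monocyclofarnesol | CC1=C(CC/C(C)=C/CO[Si](C)(C)C(C)(C)C)C(C)(C)CCC1 | intermediate
9 | (2E)-3-methyl-5-(2,6,6-trimethylcyclohex-1-en-1-yl)pent-2-en-1-ol | CC1=C(CC/C(C)=C/CO)C(C)(C)CCC1 | intermediate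
10 | 2-[(3E)-5-bromo-3-methylpent-3-en-1-yl]-1,3,3-trimethylcyclohex-1-ene | CC1=C(CC/C(C)=C/CBr)C(C)(C)CCC1 | intermediate
11 | (E)-monocyclofarnesyl phenyl sulfone | CC1=C(CC/C(C)=C/CS(=O)(=O)c2ccccc2)C(C)(C)CCC1 | intermediate
12 | hydroquinone | Oc1ccc(O)cc1 | starting material
13 | 1,4-bis(methoxymethoxy)benzene | COCOc1ccc(OCOC)cc1 | intermediate
14 | prenyl bromide | CC(C)=CCBr | starting material
15 | 1,4-bis(methoxymethoxy)-2-(3-methylbut-2-en-1-yl)benzene | COCOc1ccc(OCOC)c(CC=C(C)C)c1 | intermediate
16 | (2E)-4-[2,5-bis(methoxymethoxy)phenyl]-2-methylbut-2-en-1-ol | COCOc1ccc(OCOC)c(C/C=C(C)/CO)c1 | intermediate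
17 | 2-[(2E)-4-bromo-3-methylbut-2-en-1-yl]-1,4-bis(methoxymethoxy)benzene | COCOc1ccc(OCOC)c(C/C=C(C)/CBr)c1 | intermediate
18 | coupled C5 phenyl sulfone (racemic at C5, 2E,6E) | CC1=C(CC/C(C)=C/C(C/C(C)=C/Cc2cc(OCOC)ccc2OCOC)S(=O)(=O)c2ccccc2)C(C)(C)CCC1 | intermediate
19 | jaspaquinol bis-MOM ether | CC1=C(CC/C(C)=C/CC/C(C)=C/Cc2cc(OCOC)ccc2OCOC)C(C)(C)CCC1 | intermediate
20 | jaspaquinol | CC1=C(CC/C(C)=C/CC/C(C)=C/Cc2cc(O)ccc2O)C(C)(C)CCC1 | target

## Summary

Total steps: 16.
Longest linear sequence: 10 (steps 1, 2, 3, 6, 7, 8, 9, 14, 15, 16).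

Steps most likely to fail, with fallbacks:

1. **Step 6** (B-alkyl Suzuki at a tetrasubstituted, neopentyl-flanked triflate, with diene mono-hydroboration before it). Fallback: Pd-catalysed methoxycarbonylation of 4 to methyl β-cyclogeranate, reduction and bromination to β-cyclogeranyl bromide, γ-alkylation of the methyl acetoacetate dianion, (Z)-enol phosphate formation and Me2CuLi substitution, then DIBAL to reach 9.
2. **Step 15** (reductive desulfonylation; risk of alkene transposition or E/Z erosion). Fallback: drop the sulfone union and join the halves by sp2–sp3 coupling. The partners would be the (E)-vinyl iodide ring–CH2CH2–C(Me)=CH–I (Zr-catalysed carboalumination and iodination of the corresponding terminal alkyne) and the alkyl-9-BBN derived from ArCH2CH=C(Me)CH2CH2I.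
3. **Step 16** (acidic MOM removal next to a 2-prenyl-type hydroquinone; risk of chroman formation, polyene cyclisation or air oxidation). Fallback: carry the arene as 1,4-dimethoxybenzene through the same sequence and unmask at the end by CAN oxidation to the benzoquinone followed by Na2S2O4 reduction to jaspaquinol.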